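**Retrosynthetic overview** (benzofuranone numbering O1, C2, C3, C3a, C4–C7, C7a; primes = side chain; ring A = carbocycle, ring B = dihydrofuran)
1. Ring B is closed last: 22 ⇒ chiral hydroxy-dione 5 + terminal epoxide 20 (C3–C3a alkylation, then O1–C7a cyclodehydration; the C2–O bond is never broken).
2. 20 ⇒ pentol 18 ⇒ bis-acetonide 17 ⇒ vinyl iodide 15 + acid 8: the C6′–C7′ bond is made by nickel-electrocatalytic decarboxylative alkenylation (key convergent bond; E-alkene fixed by hydrozirconation).
3. 15 ⇒ methyl ketone 11 (from L-serine-derived ester 9, C2 bought) + pentynyl Grignard 13; chelation sets C2′ from C2.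
4. 5 (ring A, formed first by Claisen ring enlargement; C5 bought) and 8 (C9′ bought) ⇒ common keto-lactone 3 ⇒ D-glutamic-acid-derived lactone acid 1.

Assumption: 1, 9 and 12 are bought as such (1 and 9 enantiopure); all selectivities quoted are estimates.

**Step 1**
Reactants: 1 (R)-5-oxotetrahydrofuran-2-carboxylic acid
Product: 3 (R)-5-acetyldihydrofuran-2(3H)-one, via acid chloride 2 (not isolated)
Conditions: (COCl)2, DMF (cat.), CH2Cl2, 0 °C to rt, evaporate; MeMgBr (1.05 equiv), Fe(acac)3 (3 mol%), THF, −78 °C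
Reagents that add atoms: methylmagnesium bromide (C[Mg]Br)
Why: Acid chloride formation followed by iron-catalysed acylation of the Grignard reagent (ketone synthesis from an acid chloride) is much faster at −78 °C than attack on the ketone formed or on the γ-lactone, and the stereocentre bought in 1 is not involved.

**Step 2**
Reactants: 3 (R)-5-acetyldihydrofuran-2(3H)-one
Product: 5 (R)-4-hydroxycyclohexane-1,3-dione, via dilithium dianion 4 (not isolated)
Conditions: LiN(SiMe3)2 (2.3 equiv), THF, −78 °C (slow addition of 3), then to −20 °C; 1 M HCl to pH 3, 0 °C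
Reagents that add atoms: none
Why: Intramolecular Claisen (Dieckmann-type) condensation: the kinetic methyl enolate adds to the lactone carbonyl and the bridged alkoxide collapses with ring enlargement to the six-membered 1,3-dione, which is at once deprotonated to dianion 4, so the step is irreversible and the α-oxygenated stereocentre (bought, later C5) is neither broken nor enolised.

**Step 3**
Reactants: 3 (R)-5-acetyldihydrofuran-2(3H)-one
Product: 6 (R)-5-(2-hydroxypropan-2-yl)dihydrofuran-2(3H)-one
Conditions: MeMgBr (1.1 equiv), THF, −78 °C; then H2O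
Reagents that add atoms: methylmagnesium bromide (C[Mg]Br)
Why: Chemoselective Grignard 1,2-addition to the α-alkoxy ketone, which is far more electrophilic than the γ-lactone at −78 °C; the carbinol carbon carries two methyl groups, so no new stereocentre arises and the bought one (later C9′) is untouched.

**Step 4**
Reactants: 6 (R)-5-(2-hydroxypropan-2-yl)dihydrofuran-2(3H)-one
Product: 7 methyl 3-[(4R)-2,2,5,5-tetramethyl-1,3-dioxolan-4-yl]propanoate
Conditions: 2,2-dimethoxypropane, MeOH, p-TsOH·H2O (5 mol%), 40 °C; Et3N quench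
Reagents that add atoms: methanol (CO); 2,2-dimethoxypropane (COC(C)(C)OC)
Why: Acid-catalysed lactone methanolysis is pulled to the open ester by transketalisation of the freed secondary/tertiary 1,2-diol into its isopropylidene acetal (acetonide formation), leaving the stereocentre unchanged.

**Step 5**
Reactants: 7 methyl 3-[(4R)-2,2,5,5-tetramethyl-1,3-dioxolan-4-yl]propanoate
Product: 8 3-[(4R)-2,2,5,5-tetramethyl-1,3-dioxolan-4-yl]propanoic acid
Conditions: LiOH·H2O, THF/H2O (3:1), 0 °C to rt; 1 M HCl to pH 4, 0 °C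
Reagents that add atoms: lithium hydroxide ([Li+].[OH-])
Why: Ester saponification; the acetonide is stable to base and survives the brief cold acidification to pH 4.

**Step 6**
Reactants: 9 methyl (S)-2,2-dimethyl-1,3-dioxolane-4-carboxylate
Product: 11 1-[(4S)-2,2-dimethyl-1,3-dioxolan-4-yl]ethan-1-one, via Weinreb amide 10 (not isolated)
Conditions: MeNHOMe·HCl (1.5 equiv), iPrMgCl (3.0 equiv), THF, −20 °C; then MeMgBr (2.0 equiv), −20 to 0 °C; then H2O
Reagents that add atoms: methylmagnesium bromide (C[Mg]Br)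
Why: One-pot Weinreb ketone synthesis: magnesium-amide aminolysis of the ester gives 10, whose chelated tetrahedral adduct with MeMgBr cannot over-add, and the bought α-stereocentre (later C2) is kept because the basic steps are run cold.

**Step 7**
Reactants: 11 1-[(4S)-2,2-dimethyl-1,3-dioxolan-4-yl]ethan-1-one; 12 5-bromopent-2-yne
Product: 14 (2S)-2-[(4S)-2,2-dimethyl-1,3-dioxolan-4-yl]hept-5-yn-2-ol, via Grignard reagent 13 (not isolated)
Conditions: 12, Mg turnings, THF, rt; add to 11 pre-complexed with MgBr2·OEt2 (1.5 equiv), CH2Cl2, −78 °C; then H2O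
Reagents that add atoms: none
Why: Cram chelate-controlled Grignard addition: the magnesium ion bridges the carbonyl and the α-oxygen of the dioxolane, so the alkyl group enters on the face of the α-hydrogen and the bought centre (later C2) sets the tertiary carbinol (later C2′) as (S) (dr about 8:1 expected; minor epimer removed by chromatography).

**Step 8**
Reactants: 14 (2S)-2-[(4S)-2,2-dimethyl-1,3-dioxolan-4-yl]hept-5-yn-2-ol
Product: 15 (2S,5E)-2-[(4S)-2,2-dimethyl-1,3-dioxolan-4-yl]-6-iodohept-5-en-2-ol
Conditions: Cp2Zr(H)Cl (2.6 equiv), THF, rt then 45 °C; I2 (1.3 equiv), THF, 0 °C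
Reagents that add atoms: iodine (II)
Why: Hydrozirconation is a syn addition and, with excess reagent at 45 °C, equilibrates zirconium to the less hindered methyl-bearing alkyne carbon (about 9:1); iododezirconation with retention then gives the (E)-2-iodoalkene that fixes the later E geometry.

**Step 9**
Reactants: 15 (2S,5E)-2-[(4S)-2,2-dimethyl-1,3-dioxolan-4-yl]-6-iodohept-5-en-2-ol; 8 3-[(4R)-2,2,5,5-tetramethyl-1,3-dioxolan-4-yl]propanoic acid
Product: 17 (2S,5E)-2-[(4S)-2,2-dimethyl-1,3-dioxolan-4-yl]-6-methyl-8-[(4R)-2,2,5,5-tetramethyl-1,3-dioxolan-4-yl]oct-5-en-2-ol, via phthalimide ester 16 (not isolated)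
Conditions: 8, N-hydroxyphthalimide, N,N′-diisopropylcarbodiimide, DMAP (cat.), CH2Cl2, rt, filter, evaporate; 15, NiCl2·6H2O (10 mol%), 2,2′-bipyridine (10 mol%), AgNO3 (0.3 equiv), DMF, undivided cell, Mg anode, RVC cathode, constant current (about 3 F/mol), rt
Reagents that add atoms: none
Why: Nickel-electrocatalytic decarboxylative alkenylation (reductive cross-electrophile coupling): cathodic reduction of the redox-active ester 16 releases CO2 and a primary alkyl radical, which is captured by the alkenylnickel species from oxidative addition of 15 to zerovalent nickel; reductive elimination forms the C6′–C7′ bond with retention of alkene geometry and no stereocentre is touched.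

**Step 10**
Reactants: 17 (2S,5E)-2-[(4S)-2,2-dimethyl-1,3-dioxolan-4-yl]-6-methyl-8-[(4R)-2,2,5,5-tetramethyl-1,3-dioxolan-4-yl]oct-5-en-2-ol
Product: 18 (2S,3S,6E,10R)-3,7,11-trimethyldodec-6-ene-1,2,3,10,11-pentol
Conditions: AcOH/H2O (4:1), 45 °C
Reagents that add atoms: none
Why: Acid-catalysed acetal hydrolysis; aqueous acetic acid is too weak to protonate the trisubstituted alkene or ionise the tertiary alcohols, so the five hydroxyls are freed without cyclisation.

**Step 11**
Reactants: 18 (2S,3S,6E,10R)-3,7,11-trimethyldodec-6-ene-1,2,3,10,11-pentol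
Product: 20 (2S,5E,9R)-6,10-dimethyl-2-[(2S)-oxiran-2-yl]undec-5-ene-2,9,10-triol, via monotosylate 19 (not isolated)
Conditions: TsCl (1.05 equiv), Bu2SnO (5 mol%), Et3N, CH2Cl2, 0 °C; then K2CO3, MeOH, 0 °C to rt
Reagents that add atoms: none
Why: Bu2SnO-catalysed sulfonylation is selective for the primary hydroxyl of the terminal 1,2-diol (stannylene acetal activation) and the secondary alkoxide then closes the epoxide by intramolecular Williamson substitution at the primary carbon, so the C–O bond at the stereocentre (later C2) is retained.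

**Step 12**
Reactants: 20 (2S,5E,9R)-6,10-dimethyl-2-[(2S)-oxiran-2-yl]undec-5-ene-2,9,10-triol; 5 (R)-4-hydroxycyclohexane-1,3-dione
Product: 22 (2S,5R)-5-hydroxy-2-[(2S,5E,9R)-2,9,10-trihydroxy-6,10-dimethylundec-5-en-2-yl]-2,3,6,7-tetrahydro-1-benzofuran-4(5H)-one, via C-alkylated dione 21 (not isolated)
Conditions: 5 (1.5 equiv), Ti(OiPr)4 (3.0 equiv), THF, 4 Å MS, rt to 50 °C; then 1 M HCl/THF (1:4), rt
Reagents that add atoms: none
Why: Proposed new method: titanium-templated C-alkylation/cyclodehydration of a cyclic 1,3-dione with a 2,3-epoxy alcohol. Ti(OiPr)4 binds the tertiary C2′ alkoxide and the epoxide oxygen of 20 (tetravalent titanium as a tethered Lewis acid), which directs attack to the distal, unhindered CH2 (C3). Dione 5 (pKa about 5) exchanges onto a neighbouring titanium centre of the alkoxide-bridged aggregate as an O-bound enolate, so its oxygen is blocked and its soft central carbon opens the epoxide in a closed, aldol-like transition state to give 21 without touching the C2–O bond (retention at C2; C5, C2′ and C9′ unchanged). Aqueous acid then lets the C2 hydroxyl add to the ring carbonyl remote from the CH–OH and dehydrates the five-membered hemiketal to the vinylogous ester; the isomer that keeps the hydrogen-bonded α-hydroxy ketone is expected to be the thermodynamic one under these equilibrating conditions. Closest known reaction types: the Ti(OiPr)4-mediated C3-selective opening of 2,3-epoxy alcohols by amine, thiol, carboxylate and halide nucleophiles, and the base-mediated C-alkylation of cyclic 1,3-diones followed by hemiketal dehydration to 2,3-dihydrofurans.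

**Compound list**
1 | (R)-5-oxotetrahydrofuran-2-carboxylic acid | O=C1CC[C@H](C(=O)O)O1 | starting material
2 | (R)-5-oxotetrahydrofuran-2-carbonyl chloride | O=C1CC[C@H](C(=O)Cl)O1 | intermediate (not isolated)
3 | (R)-5-acetyldihydrofuran-2(3H)-one | O=C1CC[C@H](C(C)=O)O1 | intermediate
4 | dilithium (4R)-4-oxido-3-oxocyclohex-1-en-1-olate | [Li+].[Li+].[O-]C1=CC(=O)[C@H]([O-])CC1 | intermediate (not isolated)
5 | (R)-4-hydroxycyclohexane-1,3-dione | O=C1CC[C@@H](O)C(=O)C1 | intermediate
6 | (R)-5-(2-hydroxypropan-2-yl)dihydrofuran-2(3H)-one | O=C1CC[C@H](C(C)(C)O)O1 | intermediate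
7 | methyl 3-[(4R)-2,2,5,5-tetramethyl-1,3-dioxolan-4-yl]propanoate | COC(=O)CC[C@H]1OC(C)(C)OC1(C)C | intermediate
8 | 3-[(4R)-2,2,5,5-tetramethyl-1,3-dioxolan-4-yl]propanoic acid | OC(=O)CC[C@H]1OC(C)(C)OC1(C)C | intermediate
9 | methyl (S)-2,2-dimethyl-1,3-dioxolane-4-carboxylate | COC(=O)[C@@H]1COC(C)(C)O1 | starting material
10 | (S)-N-methoxy-N,2,2-trimethyl-1,3-dioxolane-4-carboxamide | CON(C)C(=O)[C@@H]1COC(C)(C)O1 | intermediate (not isolated)
11 | 1-[(4S)-2,2-dimethyl-1,3-dioxolan-4-yl]ethan-1-one | CC(=O)[C@@H]1COC(C)(C)O1 | intermediate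
12 | 5-bromopent-2-yne | CC#CCCBr | starting material
13 | pent-3-yn-1-ylmagnesium bromide | CC#CCC[Mg]Br | intermediate (not isolated)
14 | (2S)-2-[(4S)-2,2-dimethyl-1,3-dioxolan-4-yl]hept-5-yn-2-ol | CC#CCC[C@](C)(O)[C@@H]1COC(C)(C)O1 | intermediate
15 | (2S,5E)-2-[(4S)-2,2-dimethyl-1,3-dioxolan-4-yl]-6-iodohept-5-en-2-ol | C/C(I)=C\CC[C@](C)(O)[C@@H]1COC(C)(C)O1 | intermediate
16 | 1,3-dioxoisoindolin-2-yl 3-[(4R)-2,2,5,5-tetramethyl-1,3-dioxolan-4-yl]propanoate | O=C(CC[C@H]1OC(C)(C)OC1(C)C)ON1C(=O)c2ccccc2C1=O | intermediate (not isolated)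
17 | (2S,5E)-2-[(4S)-2,2-dimethyl-1,3-dioxolan-4-yl]-6-methyl-8-[(4R)-2,2,5,5-tetramethyl-1,3-dioxolan-4-yl]oct-5-en-2-ol | C/C(=C\CC[C@](C)(O)[C@@H]1COC(C)(C)O1)CC[C@H]1OC(C)(C)OC1(C)C | intermediate
18 | (2S,3S,6E,10R)-3,7,11-trimethyldodec-6-ene-1,2,3,10,11-pentol | C/C(=C\CC[C@](C)(O)[C@@H](O)CO)CC[C@@H](O)C(C)(C)O | intermediate
19 | (2S,3S,6E,10R)-2,3,10,11-tetrahydroxy-3,7,11-trimethyldodec-6-en-1-yl 4-methylbenzenesulfonate | C/C(=C\CC[C@](C)(O)[C@@H](O)COS(=O)(=O)c1ccc(C)cc1)CC[C@@H](O)C(C)(C)O | intermediate (not isolated)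
20 | (2S,5E,9R)-6,10-dimethyl-2-[(2S)-oxiran-2-yl]undec-5-ene-2,9,10-triol | C/C(=C\CC[C@](C)(O)[C@@H]1CO1)CC[C@@H](O)C(C)(C)O | intermediate
21 | (6R)-3,6-dihydroxy-2-[(2S,3S,6E,10R)-2,3,10,11-tetrahydroxy-3,7,11-trimethyldodec-6-en-1-yl]cyclohex-2-en-1-one | C/C(=C\CC[C@](C)(O)[C@@H](O)CC1=C(O)CC[C@@H](O)C1=O)CC[C@@H](O)C(C)(C)O | intermediate (not isolated)
22 | (2S,5R)-5-hydroxy-2-[(2S,5E,9R)-2,9,10-trihydroxy-6,10-dimethylundec-5-en-2-yl]-2,3,6,7-tetrahydro-1-benzofuran-4(5H)-one | C/C(=C\CC[C@](C)(O)[C@@H]1CC2=C(CC[C@@H](O)C2=O)O1)CC[C@@H](O)C(C)(C)O | target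

**Totals and risks**
Total step count: 12. Longest linear sequence: 8 steps (1 → 3 → 6 → 7 → 8 → 17 → 18 → 20 → 22; steps 1, 3, 4, 5, 9, 10, 11, 12).

Stereocentres: C5 and C9′ are bought in 1, C2 is bought in 9, and C2′ is set in step 7 under control of C2. No chiral catalyst, reagent or auxiliary is used.

The three steps most likely to fail:

Step 12 (the proposed new annulation). Risks are O- instead of C-alkylation of the dione, sluggish epoxide opening, and partial formation of the enol-ether regioisomer. The fallback uses known chemistry, sets out from 17 and comes back to the route at 22. The terminal acetonide of 17 is moved to the internal secondary/tertiary diol by acid equilibration (acetone, p-TsOH cat., rt) to give the primary alcohol F1. Oxidation (TEMPO cat., PhI(OAc)2, CH2Cl2) gives the aldehyde F2. Three-component reductive alkylation of 5 with F2 and Hantzsch ester (glycine cat., EtOH/CH2Cl2, rt; Knoevenagel condensation then transfer hydrogenation) gives the 2-alkyl dione F3. Treatment with 1 M HCl/THF then removes both acetonides and closes ring B by cyclodehydration to 22.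

Step 2 (Claisen ring enlargement). Risks are partial enolisation at the α-oxygenated stereocentre and the strained bridged intermediate. The fallback sets out from 3 and comes back at 5. Lactone 3 is opened with Me2AlN(OMe)Me (CH2Cl2, 0 °C) to the hydroxy Weinreb amide F4, which is silylated at once (TBSOTf, 2,6-lutidine) to the silyl ether F5. LiN(SiMe3)2 (THF, −78 to 0 °C) then closes ring A by an open-chain intramolecular enolate acylation, with no bridged intermediate, to the silyloxy dione F6. Aqueous HF in MeCN returns 5.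

Step 7 (diastereoselectivity of the chelate-controlled addition). The risk is that the acetonide chelates weakly, so that Felkin–Anh or β-chelate pathways erode or reverse the ratio. The fallback reverses the order in which the two carbon groups are introduced; it sets out from 10 (isolated by stopping step 6 before MeMgBr) and comes back at 14. Amide 10 is acylated with 13 (THF, −20 °C) to the pentynyl ketone F7, and the methyl group is then delivered under non-chelating Felkin–Anh control with MeTi(OiPr)3 (Et2O/THF, 0 °C to rt). Because the roles of the ketone substituent and the nucleophile are exchanged, the non-chelate pathway gives the same (S) carbinol 14.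

**Further compounds**
F1 | step 12 | [(4S,5S)-2,2,5-trimethyl-5-[(3E)-4-methyl-6-[(4R)-2,2,5,5-tetramethyl-1,3-dioxolan-4-yl]hex-3-en-1-yl]-1,3-dioxolan-4-yl]methanol | C/C(=C\CC[C@]1(C)OC(C)(C)O[C@H]1CO)CC[C@H]1OC(C)(C)OC1(C)C
F2 | step 12 | (4R,5S)-2,2,5-trimethyl-5-[(3E)-4-methyl-6-[(4R)-2,2,5,5-tetramethyl-1,3-dioxolan-4-yl]hex-3-en-1-yl]-1,3-dioxolane-4-carbaldehyde | C/C(=C\CC[C@]1(C)OC(C)(C)O[C@H]1C=O)CC[C@H]1OC(C)(C)OC1(C)C
F3 | step 12 | (6R)-3,6-dihydroxy-2-{[(4S,5S)-2,2,5-trimethyl-5-[(3E)-4-methyl-6-[(4R)-2,2,5,5-tetramethyl-1,3-dioxolan-4-yl]hex-3-en-1-yl]-1,3-dioxolan-4-yl]methyl}cyclohex-2-en-1-one | C/C(=C\CC[C@]1(C)OC(C)(C)O[C@H]1CC1=C(O)CC[C@@H](O)C1=O)CC[C@H]1OC(C)(C)OC1(C)C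
F4 | step 2 | (4R)-4-hydroxy-N-methoxy-N-methyl-5-oxohexanamide | CON(C)C(=O)CC[C@@H](O)C(C)=O
F5 | step 2 | (4R)-4-[(tert-butyldimethylsilyl)oxy]-N-methoxy-N-methyl-5-oxohexanamide | CON(C)C(=O)CC[C@@H](O[Si](C)(C)C(C)(C)C)C(C)=O
F6 | step 2 | (4R)-4-[(tert-butyldimethylsilyl)oxy]cyclohexane-1,3-dione | O=C1CC[C@@H](O[Si](C)(C)C(C)(C)C)C(=O)C1
F7 | step 7 | 1-[(4S)-2,2-dimethyl-1,3-dioxolan-4-yl]hex-4-yn-1-one | CC#CCCC(=O)[C@@H]1COC(C)(C)O1
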